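The earlier runs and the new flask stem from a simulated flask for an exercise, and the scatter is random.

In a one-step world, starting material and partner going one to one, the target climbs until the partner, the limiting reagent, is used up, at 60.0 % of the starting material charged. Thursday's flask, the one asked about, instead flattens near 22.9 %, with 76.5 % of the starting material still there at 90.0 min.

| setting | Thursday's | Monday's | flask |
|---|---|---|---|
| starting material | 0.20 M | 0.20 M | 0.20 M |
| partner | 0.12 M | 0.12 M | 0.120 M |
| second substrate | 1 M | 1 M | 1.00 M |
| protic impurity | 0.060 M | 0.060 M | 0.0600 M |
| free catalyst | 2.8 mM | 4.2 mM | 2.8 mM |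
| temperature | 60 °C | 55 °C | 60 °C |
| remark | the very flask that is asked about, followed so far | run made earlier |  |
| time |  |  | 1.5 h |

| run | time / min | target / % | starting material / % |
|---|---|---|---|
| Thursday's | 25.0 | 21.6 | 78.3 |
| Thursday's | 50.0 | 21.9 | 77.1 |
| Thursday's | 60.0 | 23.8 | 76.6 |
| Thursday's | 90.0 | 23.0 | 76.5 |
| Monday's | 0.667 | 2.7 | 96.1 |
| Monday's | 1.33 | 6.7 | 91.8 |
| Monday's | 3.00 | 12.7 | 88.2 |
| Monday's | 8.00 | 22.0 | 78.8 |

(each reading ± 0.5 percentage points)

- amber: at 1.5 h add partner, 100 % of the amount charged, then wait 50 min
- ochre: at 1.5 h raise the temperature by 15 K, then wait 50 min
- red: at 1.5 h take out 90 % of the target then present, then wait 50 min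
- blue: at 1.5 h add free catalyst, 100 % of the amount charged, then wait 50 min
- green: change nothing and wait 50 min more

- target that was removed still counts
- additions bring no volume worth counting

* target, in percent of the starting material first charged, at 1.5 h
* what to do for the largest gain in target; "none" if nothing gains more than 2 percentage points (amber / ochre / red / blue / green / none)
* target present, with what was taken out counted in, in percent of the starting material first charged, after ochre
* target present, with what was taken out counted in, in percent of the starting material first charged, after blue

My reckoning treats the catalyst as having a budget: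

budget = [target made] / [free catalyst charged] = 22.9 % × 0.20 M / 2.8 mM = 16.4

This is the target made per catalyst charged, the catalyst budget or turnover number. Blue adds the amount of catalyst charged once more, so a first pass says:

gain = budget × [added catalyst] / [starting material charged] = 23 percentage points

The weak link is that this lets the added catalyst work as well as the first charge did. Monday's flask tests it, with 4.2 mM of free catalyst at 55 °C. You can read its fading from the slopes, as shares of the charge per minute:

early slope, up to 1.33 min: 0.0504 /min

late slope, 3.00 min to 8.00 min: 0.0186 /min

fading constant, from the two slopes and their midpoints: 0.206 /min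

My estimate of Monday's ceiling, the last reading plus what the fading slope still adds: 27.4 %

This ceiling reads above Thursday's, so I take it that the ceiling moves with catalyst, though Monday's flask was also colder. Putting that back in, the extra catalyst bought less than the average:

budget of the extra catalyst = 6.42

gain from blue = 9 points

So I commit to 22.9 % now and 31.9 % after blue, and blue is my choice. Amber, ochre and red bring no new catalyst, so I hold each at 22.9 %.

The forecast parts from me on what to do. It gives 23.4 % now (22.8 % to 24 %) and chooses amber, with 18 % after ochre (13 % to 24 %) and 23.6 % after blue (22.8 % to 26 %). Its ground is that “a similar ceiling at different catalyst loadings points to equilibrium rather than catalyst death, though death is not fully excluded”.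

The flask gives 23.0 % now, and the answer is blue. Blue gains 6.5 points, reaching 29.5 %, while amber gains 0.011 points and ochre leaves 23.0 %.

    starting material + partner + free catalyst → free catalyst + target (k = 170 /M²/min, Ea = 45.0 kJ/mol)
    second substrate + partner + free catalyst → free catalyst + second product (k = 29.0 /M²/min, Ea = 57.0 kJ/mol)
    partner + free catalyst → spent catalyst A (k = 1.10 /M/min, Ea = 71.0 kJ/mol)
    free catalyst → spent catalyst B (k = 0.0460 /min, Ea = 99.0 kJ/mol)
    second substrate + protic impurity → quenched substrate (k = 0.240 /M/min, Ea = 73.0 kJ/mol)
    (constants at 60 °C)

In Thursday's flask, free catalyst has a half-life of 15 min by its passing into spent catalyst B alone, against 29 min for starting material by its step to target at 2.97 min. At 90.0 min in that flask, 0.0407 % of the catalyst is free, 60.4 % is spent catalyst A and 39.6 % is spent catalyst B, beside 77.0 % of the starting material. Blue's added catalyst made 4.67 target per catalyst, against the budget of 16.4.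

In the neighbour flask with 7.0 × 10⁻⁴ M of free catalyst, the budget gives 5.73 %. The computed target there is 7.45 %, with 77 % of its partner left at the end, against 25 % in Thursday's flask.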